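If a dying enzyme and a limiting reagent share a flask, I want one number that says which of them stops it first.

| flask | starting material | second substrate | free enzyme | added ligand | temperature | remark | time |
|---|---|---|---|---|---|---|---|
| spring | 0.20 M | 0.60 equiv | 0.01 mol% | 5.5 µM | 12 °C | run made earlier |  |
| summer | 0.20 M | 0.60 equiv | 0.01 mol% | 8.2 µM | 40 °C | run made earlier |  |
| eta | 0.20 M | 0.600 equiv | 0.01 mol% | 11 µM | 0 °C |  | 6.0 h |
| beta | 0.20 M | 0.600 equiv | 0.01 mol% | 11 µM | 25 °C |  | 6.0 h |
| alpha | 0.20 M | 0.600 equiv | 0.01 mol% | 11 µM | 50 °C |  | 6.0 h |

spring run (percent of the starting material charged)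

| time / h | target / % | starting material / % |
|---|---|---|
| 0.250 | 1.7 | 100.0 |
| 0.333 | 1.1 | 99.0 |
| 0.500 | 1.2 | 99.3 |
| 0.667 | 1.5 | 98.8 |
| 1.00 | 2.3 | 97.9 |
| 1.50 | 3.1 | 95.6 |
| 3.00 | 6.0 | 94.3 |

summer run (percent of the starting material charged)

| time / min | target / % | starting material / % |
|---|---|---|
| 2.00 | 3.6 | 96.3 |
| 6.00 | 9.1 | 89.6 |
| 12.0 | 18.6 | 82.1 |
| 15.0 | 22.2 | 77.1 |
| 25.0 | 32.8 | 65.8 |
| 30.0 | 37.8 | 61.9 |
| 40.0 | 45.0 | 54.3 |

(readings scatter by 0.5 percentage points)

- the flask with the highest amount of target, in percent of the starting material charged ("all alike" if they lie within 1.5 percentage points) (eta / beta / alpha / all alike)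
- final target, as a percentage of the starting material charged, in eta
- final target, as a percentage of the starting material charged, in beta
- final target, as a percentage of the starting material charged, in alpha

- reactions considered so far: starting material + free enzyme <-> first complex; first complex -> loaded enzyme + first product; free enzyme + added ligand <-> idle complex; free enzyme -> unfolded enzyme; second substrate + loaded enzyme <-> second complex; second complex -> free enzyme + target

I treat the starting material as falling first order and work in logarithms. In the summer run its pace is 0.0164 min⁻¹ up to 12.0 min, but 0.0128 min⁻¹ from 25.0 min to 40.0 min. If I put that slowing down to a fading catalyst and not to the falling second substrate, the catalyst has a life of about 106 min, an estimate with wide scatter. The pace times the shorter of that life and the time allowed is the reach, the logarithmic fall of starting material the flask can pay for; in the summer run, counting the full life, it is 1.75. The second substrate is the limiting reagent at 0.600 equiv, so the fall needs to go no further than 0.916, and the summer reach exceeds that.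

The spring run's pace of 3.26 × 10⁻⁴ min⁻¹ gives one power of ten in every 16.4 K, with the ligand differences ignored. Stepping down from the summer run, I give beta a pace of 0.121 h⁻¹, and 6.0 h gives a reach of 0.725, short of the need, so I expect 51.5% target. The same step gives eta a reach of 0.0219, or about 2.17% target.

Alpha is the weak link. A life shrinking at the pace's rate keeps the summer reach in my reckoning, but life was read at one temperature. I reforge this with a guess: unfolding gains a power of ten in half that span, 8.22 K. Alpha's pace of 0.0667 min⁻¹ and life of 6.46 min then give a reach of 0.430, or 35.0% target. On that guess beta's life of 118 h outlasts its time, so I commit to beta, with more target than alpha.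

The forecast, which differs from my pick, names alpha with 1%, 38% and 50% for eta, beta and alpha, while granting that “alpha may stall short of the cap”. The flasks give 1.22%, 57.6% and 20.6%, so beta holds the most target.

    starting material + free enzyme ⇌ first complex (K = 1.68 M⁻¹, k = 1430 M⁻¹ s⁻¹, Ea = 38.0 kJ mol⁻¹, ΔH = 33.0 kJ mol⁻¹)
    first complex → loaded enzyme + first product (k = 1.99 s⁻¹, Ea = 79.0 kJ mol⁻¹)
    free enzyme + added ligand ⇌ idle complex, settled at all times (K = 54000 M⁻¹, ΔH = −45.0 kJ mol⁻¹)
    free enzyme → unfolded enzyme (k = 1.86 × 10⁻⁶ s⁻¹, Ea = 273 kJ mol⁻¹)
    second substrate + loaded enzyme ⇌ second complex (K = 249 M⁻¹, k = 239 M⁻¹ s⁻¹, Ea = 38.0 kJ mol⁻¹, ΔH = −33.0 kJ mol⁻¹)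
    second complex → free enzyme + target (k = 26.1 s⁻¹, Ea = 55.0 kJ mol⁻¹)
    (constants at 25 °C)

In alpha, 100% of the catalyst is unfolded enzyme at 6.00 h, and without that step alpha ends at 60.0% instead of 20.6%. Alpha's reach, read from its remaining starting material, is 0.231, below both the need of 0.916 and the summer reach of 1.75, and at my pace that means a life near 3.46 min. I give a flask like eta kept at 15 °C a time-bound reach of 0.179, which means 16.4% target, and it holds 16.0%.

The runs stem from a simulated flask with made-up constants; noise was put on by code.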